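## Retrosynthetic overview

1. The (Z)-4-hydroxycinnamate is built last, on the molecule, by a Z-selective Horner–Wadsworth–Emmons reaction of a C19 diaryl-phosphonoacetate; this leads back to labda-13(16),14-diene-8α,19-diol (19).
2. Side chain: C11–C12 by alkylation of a C11 phenylsulfonyl carbanion with 2,3-dibromopropene, C13–C14 by Suzuki vinylation, then reductive removal of the sulfone.
3. Ring B (formed second): C8–C9 by SmI2 ketyl–olefin cyclisation of the C8 methyl ketone onto a C9=C11 vinyl sulfone; this sets C8 and C9.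
4. Ring A (formed first): C1–C10 and C4–C5 in one catalytic enantioselective Diels–Alder reaction of (E)-2-methyl-6-oxohept-2-enal (C5–C10, C17, C20; from sulcatone) with a (3Z)-1-phenylthio diene (C1–C4, C18, C19). The sulfur is a traceless regiocontrol element, removed later together with the C2=C3 bond.
5. Enabling feature: ring A is an all-carbon six-membered ring whose C5–C10 edge carries H/CH3 trans and C6/C9 trans (the trans A/B fusion), which is the retron of an (E)-2-methyl-2-enal with C9 as the formyl carbon; the C1–C2–C3–C4 arc ends at quaternary C4 (CH3, CH2O), a 4,4-disubstituted diene terminus.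

Key step: step 4

Remark: labdane numbering (C1–C20) and α/β descriptors (β = face of the C10 methyl) are used for all intermediates; any (1Z) isomer of diene 5 formed in step 1 is assumed to be separable and unreactive in step 4.

## Route

Step 1
Reactants: 1 4-methylfuran-2(5H)-one; 2 diethyl [(phenylsulfanyl)methyl]phosphonate
Product: 4 (2Z,4E)-2-methyl-5-(phenylsulfanyl)penta-2,4-dien-1-ol, via lactol 3 (not isolated)
Conditions: i-Bu2AlH (1.05 equiv), CH2Cl2, −78 °C; then 2/n-BuLi (THF, −78 °C), −78 °C → rt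
Reagents that add atoms: none
Why: One-pot half-reduction of the butenolide to its aluminium lactolate and Horner–Wadsworth–Emmons olefination of the ring-opened hydroxy-enal; the 2Z geometry (CH2OH cis to the new vinyl group) is inherited from the ring and the new vinyl sulfide bond is expected to form mainly E.

Step 2
Reactants: 4 (2Z,4E)-2-methyl-5-(phenylsulfanyl)penta-2,4-dien-1-ol
Product: 5 tert-butyl(dimethyl){[(2Z,4E)-2-methyl-5-(phenylsulfanyl)penta-2,4-dien-1-yl]oxy}silane
Conditions: TBSCl, imidazole, CH2Cl2, 0 °C → rt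
Reagents that add atoms: tert-butyldimethylsilyl chloride CC(C)(C)[Si](C)(C)Cl
Why: Standard silylation of a primary allylic alcohol; the bulky, weakly basic silyl ether is chosen to resist ionisation under the Lewis acid of step 4.

Step 3
Reactants: 6 6-methylhept-5-en-2-one
Product: 8 (E)-2-methyl-6-oxohept-2-enal, via allylic alcohol 7 (not isolated)
Conditions: SeO2 (0.5 equiv), t-BuOOH, salicylic acid (cat.), CH2Cl2, rt; then MnO2, CH2Cl2, rt
Reagents that add atoms: selenium dioxide O=[Se]=O; tert-butyl hydroperoxide (restores SeO2) CC(C)(C)OO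
Why: Allylic oxidation by SeO2 (ene reaction, then [2,3]-sigmatropic shift) is selective for the (E)-methyl of the trisubstituted alkene at room temperature, and MnO2 oxidises only the allylic alcohol, leaving the ketone.

Step 4
Reactants: 5 tert-butyl(dimethyl){[(2Z,4E)-2-methyl-5-(phenylsulfanyl)penta-2,4-dien-1-yl]oxy}silane; 8 (E)-2-methyl-6-oxohept-2-enal
Product: 9 ring A aldehyde, 5-{[(tert-butyldimethylsilyl)oxy]methyl}-1,5-dimethyl-6-(3-oxobutyl)-2-(phenylsulfanyl)cyclohex-3-ene-1-carbaldehyde (labdane numbering: 10β-CH3, 10α-CHO, 1α-SPh, 4α-CH3, 4β-CH2OSi, 5α-H, Δ2)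
Conditions: (R)-1-(2-methylphenyl)-3,3-diphenyltetrahydro-1H,3H-pyrrolo[1,2-c][1,3,2]oxazaborole (20 mol %), Tf2NH (18 mol %), CH2Cl2, −78 → −40 °C
Reagents that add atoms: none
Why: The triflimide-activated oxazaborolidine binds the formyl group of 8, and the s-trans enal undergoes an asynchronous normal-demand [4+2] cycloaddition with s-cis 5; the closest known reaction type is the chiral oxazaborolidinium-catalysed Diels–Alder addition of 2-substituted enals to 1-heteroatom-substituted dienes. Ring A is closed by intermolecular suprafacial [4+2] cycloaddition, the C4–C5 bond (nucleophilic diene terminus to the enal β-carbon) leading and the C1–C10 bond following. C5 and C10 (H/CH3 trans, C6/C9 trans) follow from the E geometry of 8; C4 (CH2OSi β, CH3 α) follows from the 3Z geometry of 5 combined with the formyl-endo transition state, which also sets the sacrificial C1 centre; the absolute sense comes from the catalyst, which must deliver the diene to the Cα-Si face (C10-Si/C5-Re) of bound 8, and the (R)-catalyst is assigned on the basis of the accepted formyl C–H···O binding model. The step needs regiochemistry with sulfur next to the formyl-bearing carbon, secured by the C1 phenylthio donor (largest HOMO coefficient at C4) and by the fact that the other orientation would join two quaternary carbons. It needs endo selectivity, secured by the activated formyl group together with the exo preference of the β-alkyl chain, and reactivity despite the inward CH2OSi group, secured by the cationic Lewis acid and the sulfur donor.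

Step 5
Reactants: 9 ring A aldehyde; 10 diethyl [(phenylsulfonyl)methyl]phosphonate
Product: 11 ring A (E)-vinyl sulfone, 4-{6-{[(tert-butyldimethylsilyl)oxy]methyl}-2,6-dimethyl-2-[(E)-2-(phenylsulfonyl)ethenyl]-3-(phenylsulfanyl)cyclohex-4-en-1-yl}butan-2-one (stereocentres as in 9)
Conditions: NaH, THF, 0 °C → rt
Reagents that add atoms: none
Why: Horner–Wadsworth–Emmons olefination is chemoselective for the aldehyde over the methyl ketone and gives the (E)-vinyl sulfone; C10 is quaternary, so no stereocentre can epimerise.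

Step 6
Reactants: 11 ring A (E)-vinyl sulfone
Product: 12 19-[(tert-butyldimethylsilyl)oxy]-11-(phenylsulfonyl)-1α-(phenylsulfanyl)-12,13,14,15,16-pentanorlabd-2-en-8α-ol
Conditions: SmI2 (2.5 equiv), HMPA, t-BuOH, THF, −78 °C
Reagents that add atoms: none
Why: SmI2 ketyl–olefin reductive cyclisation (6-exo-trig) closes ring B through a chair-like transition state in which the bulky samarium-bound oxygen is equatorial and anti to the equatorial sulfonylvinyl acceptor, which should give 8α-OH/8β-CH3 and 9α-H (9β side chain) on a trans-decalin.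

Step 7
Reactants: 12 hydroxy sulfone with C1 sulfide
Product: 13 19-[(tert-butyldimethylsilyl)oxy]-11-(phenylsulfonyl)-12,13,14,15,16-pentanorlabdan-8α-ol
Conditions: Raney Ni (W-2, excess), H2 (1 atm), EtOH, 25 → 50 °C
Reagents that add atoms: none
Why: Raney Ni hydrogenolysis of the allylic C–S bond and hydrogenation of the disubstituted ring A alkene occur in one operation; the aryl sulfone, silyl ether and tertiary alcohol are inert, and C1 ceases to be a stereocentre.

Step 8
Reactants: 13 saturated hydroxy sulfone; 14 2,3-dibromoprop-1-ene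
Product: 15 13-bromo-19-[(tert-butyldimethylsilyl)oxy]-11-(phenylsulfonyl)-14,15-dinorlabd-13(16)-en-8α-ol (C11 epimers)
Conditions: n-BuLi (2.2 equiv), THF/DMPU, −78 °C; then 14, −78 → −20 °C
Reagents that add atoms: none
Why: Alkylation of the α-sulfonyl carbanion (formed as the O,C-dianion) by the allylic bromide (SN2); the new C11 centre forms without control and is erased in step 10.

Step 9
Reactants: 15 bromoalkene sulfone; 16 4,4,5,5-tetramethyl-2-vinyl-1,3,2-dioxaborolane
Product: 17 19-[(tert-butyldimethylsilyl)oxy]-11-(phenylsulfonyl)labda-13(16),14-dien-8α-ol (C11 epimers)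
Conditions: PdCl2(dppf) (5 mol %), K3PO4, THF/H2O, 60 °C
Reagents that add atoms: none
Why: Suzuki–Miyaura coupling of a 2-bromoalkene with a vinylboronate is a standard entry to 2-substituted buta-1,3-dienes and tolerates the free tertiary alcohol and the sulfone.

Step 10
Reactants: 17 diene sulfone
Product: 18 19-[(tert-butyldimethylsilyl)oxy]labda-13(16),14-dien-8α-ol
Conditions: Na/Hg (6 %), Na2HPO4, MeOH/THF, −20 °C
Reagents that add atoms: none
Why: Reductive desulfonylation by electron transfer (as in the Julia sequence) removes the activating group; the unactivated 1,3-diene is not reduced by the amalgam.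

Step 11
Reactants: 18 silyl ether
Product: 19 labda-13(16),14-diene-8α,19-diol
Conditions: Bu4NF, THF, 25 → 50 °C
Reagents that add atoms: none
Why: Fluoride cleavage of the neopentyl silyl ether; no other group is fluoride-sensitive.

Step 12
Reactants: 19 diol; 20 bromoacetyl bromide
Product: 21 8α-hydroxylabda-13(16),14-dien-19-yl bromoacetate
Conditions: pyridine, CH2Cl2, −20 °C
Reagents that add atoms: none
Why: Acylation occurs at the primary C19 hydroxyl only; the hindered tertiary C8 hydroxyl does not react under these conditions.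

Step 13
Reactants: 21 bromoacetate; 22 diphenyl phosphite
Product: 23 8α-hydroxylabda-13(16),14-dien-19-yl (diphenoxyphosphoryl)acetate
Conditions: Et3N, CH2Cl2, 0 °C → rt
Reagents that add atoms: none
Why: Michaelis–Becker-type P-alkylation of the phosphite by the α-bromo ester gives the diaryl phosphonoacetate needed for Z-selective olefination.

Step 14
Reactants: 23 phosphonoacetate; 24 4-[(tert-butyldimethylsilyl)oxy]benzaldehyde
Product: 25 8α-hydroxylabda-13(16),14-dien-19-yl (Z)-3-{4-[(tert-butyldimethylsilyl)oxy]phenyl}prop-2-enoate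
Conditions: NaH (1.05 equiv), THF, −78 °C; then 24, −78 → −40 °C
Reagents that add atoms: none
Why: Z-selective Horner–Wadsworth–Emmons reaction: with the electron-poor diaryl phosphonate the oxaphosphetane collapses faster than the adducts equilibrate, so the Z-cinnamate should form under kinetic control.

Step 15
Reactants: 25 silyl-protected ester
Product: 26 8α-hydroxylabda-13(16),14-dien-19-yl (Z)-3-(4-hydroxyphenyl)prop-2-enoate (CNP0197278.1)
Conditions: HF·pyridine, pyridine, THF, 0 °C, dark
Reagents that add atoms: none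
Why: Buffered fluoride desilylation of the aryl silyl ether avoids a free phenoxide, which would lower the barrier to Z→E isomerisation; the ester, diene and tertiary alcohol are untouched.

## Compound list

1 | 4-methylfuran-2(5H)-one | CC1=CC(=O)OC1 | starting material
2 | diethyl [(phenylsulfanyl)methyl]phosphonate | CCOP(=O)(CSc1ccccc1)OCC | starting material
3 | 4-methyl-2,5-dihydrofuran-2-ol (lactol, present as its aluminium alkoxide) | CC1=CC(O)OC1 | intermediate
4 | (2Z,4E)-2-methyl-5-(phenylsulfanyl)penta-2,4-dien-1-ol | OC/C(C)=C\C=C\Sc1ccccc1 | intermediate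
5 | tert-butyl(dimethyl){[(2Z,4E)-2-methyl-5-(phenylsulfanyl)penta-2,4-dien-1-yl]oxy}silane | CC(C)(C)[Si](C)(C)OC/C(C)=C\C=C\Sc1ccccc1 | intermediate
6 | 6-methylhept-5-en-2-one | CC(=O)CCC=C(C)C | starting material
7 | (E)-7-hydroxy-6-methylhept-5-en-2-one | CC(=O)CC/C=C(\C)CO | intermediate
8 | (E)-2-methyl-6-oxohept-2-enal | CC(=O)CC/C=C(\C)C=O | intermediate
9 | ring A aldehyde (10β-CH3, 10α-CHO, 1α-SPh, 4α-CH3, 4β-CH2OTBS, 5α-H, Δ2) | O=C[C@@]1(C)[C@@H](Sc2ccccc2)C=C[C@](C)(CO[Si](C)(C)C(C)(C)C)[C@@H]1CCC(C)=O | intermediate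
10 | diethyl [(phenylsulfonyl)methyl]phosphonate | CCOP(=O)(CS(=O)(=O)c1ccccc1)OCC | starting material
11 | ring A (E)-vinyl sulfone (stereocentres as in 9) | O=S(=O)(/C=C/[C@@]1(C)[C@@H](Sc2ccccc2)C=C[C@](C)(CO[Si](C)(C)C(C)(C)C)[C@@H]1CCC(C)=O)c1ccccc1 | intermediate
12 | 19-[(tert-butyldimethylsilyl)oxy]-11-(phenylsulfonyl)-1α-(phenylsulfanyl)-12,13,14,15,16-pentanorlabd-2-en-8α-ol | O=S(=O)(C[C@@H]1[C@@]2(C)[C@@H](Sc3ccccc3)C=C[C@](C)(CO[Si](C)(C)C(C)(C)C)[C@@H]2CC[C@@]1(C)O)c1ccccc1 | intermediate
13 | 19-[(tert-butyldimethylsilyl)oxy]-11-(phenylsulfonyl)-12,13,14,15,16-pentanorlabdan-8α-ol | O=S(=O)(C[C@@H]1[C@@]2(C)CCC[C@](C)(CO[Si](C)(C)C(C)(C)C)[C@@H]2CC[C@@]1(C)O)c1ccccc1 | intermediate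
14 | 2,3-dibromoprop-1-ene | C=C(Br)CBr | starting material
15 | 13-bromo-19-[(tert-butyldimethylsilyl)oxy]-11-(phenylsulfonyl)-14,15-dinorlabd-13(16)-en-8α-ol (C11 epimers) | C=C(Br)CC([C@@H]1[C@@]2(C)CCC[C@](C)(CO[Si](C)(C)C(C)(C)C)[C@@H]2CC[C@@]1(C)O)S(=O)(=O)c1ccccc1 | intermediate
16 | 4,4,5,5-tetramethyl-2-vinyl-1,3,2-dioxaborolane | C=CB1OC(C)(C)C(C)(C)O1 | starting material
17 | 19-[(tert-butyldimethylsilyl)oxy]-11-(phenylsulfonyl)labda-13(16),14-dien-8α-ol (C11 epimers) | C=CC(=C)CC([C@@H]1[C@@]2(C)CCC[C@](C)(CO[Si](C)(C)C(C)(C)C)[C@@H]2CC[C@@]1(C)O)S(=O)(=O)c1ccccc1 | intermediate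
18 | 19-[(tert-butyldimethylsilyl)oxy]labda-13(16),14-dien-8α-ol | C=CC(=C)CC[C@@H]1[C@@]2(C)CCC[C@](C)(CO[Si](C)(C)C(C)(C)C)[C@@H]2CC[C@@]1(C)O | intermediate
19 | labda-13(16),14-diene-8α,19-diol | C=CC(=C)CC[C@@H]1[C@@]2(C)CCC[C@](C)(CO)[C@@H]2CC[C@@]1(C)O | intermediate
20 | bromoacetyl bromide | BrCC(Br)=O | starting material
21 | 8α-hydroxylabda-13(16),14-dien-19-yl bromoacetate | C=CC(=C)CC[C@@H]1[C@@]2(C)CCC[C@](C)(COC(=O)CBr)[C@@H]2CC[C@@]1(C)O | intermediate
22 | diphenyl phosphite | O=[PH](Oc1ccccc1)Oc1ccccc1 | starting material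
23 | 8α-hydroxylabda-13(16),14-dien-19-yl (diphenoxyphosphoryl)acetate | C=CC(=C)CC[C@@H]1[C@@]2(C)CCC[C@](C)(COC(=O)CP(=O)(Oc3ccccc3)Oc3ccccc3)[C@@H]2CC[C@@]1(C)O | intermediate
24 | 4-[(tert-butyldimethylsilyl)oxy]benzaldehyde | O=Cc1ccc(O[Si](C)(C)C(C)(C)C)cc1 | starting material
25 | 8α-hydroxylabda-13(16),14-dien-19-yl (Z)-3-{4-[(tert-butyldimethylsilyl)oxy]phenyl}prop-2-enoate | C=CC(=C)CC[C@@H]1[C@@]2(C)CCC[C@](C)(COC(=O)/C=C\c3ccc(O[Si](C)(C)C(C)(C)C)cc3)[C@@H]2CC[C@@]1(C)O | intermediate
26 | 8α-hydroxylabda-13(16),14-dien-19-yl (Z)-3-(4-hydroxyphenyl)prop-2-enoate (CNP0197278.1) | C=CC(=C)CC[C@@H]1[C@@]2(C)CCC[C@](C)(COC(=O)/C=C\c3ccc(O)cc3)[C@@H]2CC[C@@]1(C)O | target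

## Step count and risks

Total step count: 15. Longest linear sequence: 14 steps (steps 1, 2 and 4–15).

**Step 4 (Diels–Alder).** The cycloaddition of the inward-substituted diene may be too slow, so that ionisation or oligomerisation of the dienyl sulfide competes, or endo and facial selectivity may be insufficient. The fallback sets out from 8 (with 5) and returns at 9. Enal 8 is condensed with threo-butane-2,3-diol (PPTS, benzene, water removal) to the bis-dioxolane of 8 F1; the diol is of the handedness that ultimately delivers 9. TMSOTf with 2,6-di-tert-butylpyridine in CH2Cl2 at −78 °C ionises the allylic acetal to a vinyl-dioxolenium ion, which adds 5 in a stepwise cationic [4+2] process with the same regiochemistry. This gives the bis-dioxolane of 9 F2, with face control from the covalently bound C2-symmetric diol and diastereomers that can be separated. Mild aqueous acid (PPTS, acetone/H2O) then hydrolyses both acetals to 9.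

**Step 6 (SmI2 cyclisation).** Simple reduction of the vinyl sulfone or C–S cleavage may outrun ring closure, or the ketyl may close to the C8 epimer. The fallback sets out from 9 and returns at 19; it uses the enoate acceptor and builds the side chain by displacement instead of sulfone alkylation.
- Aldehyde 9 and triethyl phosphonoacetate (NaH, THF) give the ethyl (E)-enoate F3.
- SmI2, MeOH, THF, −78 °C closes ring B to ethyl 8α-hydroxy-1α-(phenylsulfanyl)-19-silyloxy-13,14,15,16-tetranorlabd-2-en-12-oate F4.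
- Raney Ni/H2 gives the saturated hydroxy ester F5.
- Et3SiOTf and 2,6-lutidine give the 8-O-triethylsilyl ether F6, so that the later C12 leaving group cannot close a tetrahydrofuran onto O8.
- LiAlH4 gives the 12-ol F7, and I2, PPh3, imidazole give the 12-iodide F8.
- Buta-1,3-dien-2-ylmagnesium chloride (from 2-chlorobuta-1,3-diene and Mg) with catalytic Li2CuCl4 in THF gives the bis-silyl labdadiene F9.
- Bu4NF removes both silyl groups to give 19.

**Step 14 (Z-selective olefination).** Z selectivity may erode on the hindered substrate-bound phosphonate, or the product may isomerise from Z to E. The fallback sets out from 19 and returns at 26; the Z-alkene is made and purified on a small fragment before attachment. 4-(Allyloxy)benzaldehyde and ethyl (diphenoxyphosphoryl)acetate (NaH, THF, −78 °C) give ethyl (Z)-3-[4-(allyloxy)phenyl]prop-2-enoate F10, which is freed of E isomer by chromatography. LiOH in THF/H2O in the dark gives (Z)-3-[4-(allyloxy)phenyl]prop-2-enoic acid F11. Carbodiimide esterification (DCC, catalytic DMAP, CH2Cl2, 0 °C) with the primary hydroxyl of 19 gives the O-allyl ether of 26 F12. Pd(PPh3)4 with morpholine in THF removes the allyl group to give 26.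

## Further compounds

F1 | step 4 | 4,5-dimethyl-2-[(E)-5-(2,4,5-trimethyl-1,3-dioxolan-2-yl)pent-2-en-2-yl]-1,3-dioxolane (one enantiomer, both rings 4,5-trans; diol stereochemistry not shown here or in F2) | CC1OC(/C(C)=C/CCC2(C)OC(C)C(C)O2)OC1C
F2 | step 4 | bis(trans-4,5-dimethyl-1,3-dioxolane) acetal of 9 | CC1OC(OC1C)[C@@]2(C)[C@@H](Sc3ccccc3)C=C[C@](C)(CO[Si](C)(C)C(C)(C)C)[C@@H]2CCC4(C)OC(C)C(C)O4
F3 | step 6 | ethyl (E)-3-[ring A of 9]prop-2-enoate (enoate analogue of 11) | CCOC(=O)/C=C/[C@@]1(C)[C@@H](Sc2ccccc2)C=C[C@](C)(CO[Si](C)(C)C(C)(C)C)[C@@H]1CCC(C)=O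
F4 | step 6 | ethyl 19-[(tert-butyldimethylsilyl)oxy]-8α-hydroxy-1α-(phenylsulfanyl)-13,14,15,16-tetranorlabd-2-en-12-oate | CCOC(=O)C[C@@H]1[C@@]2(C)[C@@H](Sc3ccccc3)C=C[C@](C)(CO[Si](C)(C)C(C)(C)C)[C@@H]2CC[C@@]1(C)O
F5 | step 6 | ethyl 19-[(tert-butyldimethylsilyl)oxy]-8α-hydroxy-13,14,15,16-tetranorlabdan-12-oate | CCOC(=O)C[C@@H]1[C@@]2(C)CCC[C@](C)(CO[Si](C)(C)C(C)(C)C)[C@@H]2CC[C@@]1(C)O
F6 | step 6 | ethyl 19-[(tert-butyldimethylsilyl)oxy]-8α-[(triethylsilyl)oxy]-13,14,15,16-tetranorlabdan-12-oate | CCOC(=O)C[C@@H]1[C@@]2(C)CCC[C@](C)(CO[Si](C)(C)C(C)(C)C)[C@@H]2CC[C@@]1(C)O[Si](CC)(CC)CC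
F7 | step 6 | 19-[(tert-butyldimethylsilyl)oxy]-8α-[(triethylsilyl)oxy]-13,14,15,16-tetranorlabdan-12-ol | OCC[C@@H]1[C@@]2(C)CCC[C@](C)(CO[Si](C)(C)C(C)(C)C)[C@@H]2CC[C@@]1(C)O[Si](CC)(CC)CC
F8 | step 6 | 12-iodo-19-[(tert-butyldimethylsilyl)oxy]-8α-[(triethylsilyl)oxy]-13,14,15,16-tetranorlabdane | ICC[C@@H]1[C@@]2(C)CCC[C@](C)(CO[Si](C)(C)C(C)(C)C)[C@@H]2CC[C@@]1(C)O[Si](CC)(CC)CC
F9 | step 6 | 19-[(tert-butyldimethylsilyl)oxy]-8α-[(triethylsilyl)oxy]labda-13(16),14-diene | C=CC(=C)CC[C@@H]1[C@@]2(C)CCC[C@](C)(CO[Si](C)(C)C(C)(C)C)[C@@H]2CC[C@@]1(C)O[Si](CC)(CC)CC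
F10 | step 14 | ethyl (Z)-3-[4-(prop-2-en-1-yloxy)phenyl]prop-2-enoate | CCOC(=O)/C=C\c1ccc(OCC=C)cc1
F11 | step 14 | (Z)-3-[4-(prop-2-en-1-yloxy)phenyl]prop-2-enoic acid | OC(=O)/C=C\c1ccc(OCC=C)cc1
F12 | step 14 | 8α-hydroxylabda-13(16),14-dien-19-yl (Z)-3-[4-(prop-2-en-1-yloxy)phenyl]prop-2-enoate | C=CC(=C)CC[C@@H]1[C@@]2(C)CCC[C@](C)(COC(=O)/C=C\c3ccc(OCC=C)cc3)[C@@H]2CC[C@@]1(C)O
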